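**Retrosynthetic overview**
- Feature: in ring A (the benzo ring of the benzofuran) a free C5–OH sits next to unsubstituted C4–H, followed by C6–OMe and C7–prenyl. A ketene carbon (C5) with its α-CH (C4) leaves this pattern when it closes onto a two-carbon enol ether arm (C7, C6).
- After removal of the 3'-O-silyl group, the C5–C6 bond is cut. Ring A opens to a furan-3-ylketene with a 1-methoxy-5-methylhexa-1,4-dien-2-yl arm at furan C2, and the ketene goes back to a furan-3-yl diazomethyl ketone (photo-Wolff).
- The diazoketone comes from the furan-3-carboxylic acid. The enol ether comes from Wittig methoxymethylenation of a C2 ketone, itself made by carboxylate-directed C2 lithiation and acylation with a Weinreb amide.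
- The aryl–furan bond (benzofuran C2–C1') is a Suzuki coupling of 5-bromofuran-3-carboxylic acid with a boronate obtained by C–H borylation of silylated 3-methoxyphenol.
- Ring order: the aryl ring and the furan are bought. Ring A is the only ring built, and it is formed last.

Key step: step 8

Assumption: the Wittig reaction is expected to give both enol ether geometries. The (E)-isomer is drawn and numbered, and the (Z)-isomer is carried along unseparated because both lead to the same phenol in the key step.
Assumption: carboxylic acids react as their carboxylate salts in basic media and are named, drawn and numbered in the neutral form that the acidic work-up returns.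

**Step 1**
Reactants: 1 3-methoxyphenol
Product: 2 triisopropyl(3-methoxyphenoxy)silane
Conditions: iPr3SiCl, imidazole, DMF, rt
Reagents that add atoms: chlorotriisopropylsilane, CC(C)[Si](Cl)(C(C)C)C(C)C
Why: Imidazole-promoted O-silylation of a phenol is routine, and the bulky triisopropylsilyl ether should outlast aqueous carbonate, lithium amide and ylide yet fall to fluoride at the end.

**Step 2**
Reactants: 2 triisopropyl(3-methoxyphenoxy)silane
Product: 3 2-[3-methoxy-5-(triisopropylsilyloxy)phenyl]-4,4,5,5-tetramethyl-1,3,2-dioxaborolane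
Conditions: B2pin2 (1.0 equiv), [Ir(OMe)(cod)]2 (1.5 mol %), 4,4'-di-tert-butyl-2,2'-bipyridine (3 mol %), THF, 80 °C
Reagents that add atoms: bis(pinacolato)diboron, CC1(C)OB(OC1(C)C)B1OC(C)(C)C(C)(C)O1
Why: The iridium-catalysed aromatic C–H borylation (Hartwig–Miyaura borylation) is governed by sterics, and in this 1,3-disubstituted arene only C5–H has no ortho neighbour.

**Step 3**
Reactants: 3 2-[3-methoxy-5-(triisopropylsilyloxy)phenyl]-4,4,5,5-tetramethyl-1,3,2-dioxaborolane; 4 5-bromofuran-3-carboxylic acid
Product: 5 5-[3-methoxy-5-(triisopropylsilyloxy)phenyl]furan-3-carboxylic acid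
Conditions: Pd(dppf)Cl2 (3 mol %), K2CO3 (3 equiv), 1,4-dioxane/H2O (4:1), 80 °C; then 1 M HCl to pH 3
Reagents that add atoms: none
Why: In this Suzuki–Miyaura coupling the α-bromofuran undergoes oxidative addition readily, extra base accommodates the acid, and the hindered aryl silyl ether should tolerate aqueous carbonate at this temperature.

**Step 4**
Reactants: 6 4-methylpent-3-enoic acid
Product: 7 N-methoxy-N,4-dimethylpent-3-enamide
Conditions: MeNH(OMe)·HCl, EDC·HCl, N-methylmorpholine, CH2Cl2, 0 °C → rt
Reagents that add atoms: N,O-dimethylhydroxylamine hydrochloride, CNOC.Cl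
Why: Carbodiimide amide coupling under weakly basic conditions at low temperature should give the Weinreb amide without moving the β,γ-alkene into conjugation.

**Step 5**
Reactants: 5 5-[3-methoxy-5-(triisopropylsilyloxy)phenyl]furan-3-carboxylic acid; 7 N-methoxy-N,4-dimethylpent-3-enamide
Product: 10 5-[3-methoxy-5-(triisopropylsilyloxy)phenyl]-2-(4-methylpent-3-enoyl)furan-3-carboxylic acid, via dilithio furoate 8 (not isolated), via tetrahedral lithium adduct 9 (not isolated)
Conditions: LiN(iPr)2 (2.2 equiv), THF, −78 °C; then 7 (1.5 equiv), −78 → −20 °C; cold 1 M HCl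
Reagents that add atoms: none
Why: Two equivalents of amide base give the carboxylate-directed C2-lithiated dianion (directed metalation at the only free furan α-position), and the Weinreb ketone synthesis stops at chelated adduct 9, which blocks over-addition and masks the acidic CH2 of the ketone until the cold acidic quench.

**Step 6**
Reactants: 10 5-[3-methoxy-5-(triisopropylsilyloxy)phenyl]-2-(4-methylpent-3-enoyl)furan-3-carboxylic acid; 11 (methoxymethyl)triphenylphosphonium chloride
Product: 13 2-[(E)-1-methoxy-5-methylhexa-1,4-dien-2-yl]-5-[3-methoxy-5-(triisopropylsilyloxy)phenyl]furan-3-carboxylic acid, via methoxymethylene ylide 12 (not isolated)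
Conditions: 11 (3 equiv), KOtBu (4 equiv), THF, 0 °C; then 10, 0 °C → rt; cold aq NaH2PO4 (pH 5), product used promptly
Reagents that add atoms: none
Why: Wittig methoxymethylenation with the non-stabilised ylide works on ortho-acyl and ortho-formyl aromatic carboxylates when one extra equivalent of base takes the acid proton, the excess ylide offsets reversible enolisation of the CH2 between carbonyl and alkene, and the trisubstituted alkene has little drive to move into conjugation.

**Step 7**
Reactants: 13 2-[(E)-1-methoxy-5-methylhexa-1,4-dien-2-yl]-5-[3-methoxy-5-(triisopropylsilyloxy)phenyl]furan-3-carboxylic acid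
Product: 16 2-diazo-1-{2-[(E)-1-methoxy-5-methylhexa-1,4-dien-2-yl]-5-[3-methoxy-5-(triisopropylsilyloxy)phenyl]furan-3-yl}ethanone, via acid chloride 14 (not isolated), via C-silyl diazoketone 15 (not isolated)
Conditions: Me2C=C(Cl)NMe2 (1.1 equiv), CH2Cl2, 0 °C; then Me3SiCHN2 (2 equiv), Et3N, THF/MeCN (1:1), 0 °C → rt; aq NaHCO3
Reagents that add atoms: trimethylsilyldiazomethane, C[Si](C)(C)C=[N+]=[N-]
Why: The α-chloroenamine converts the acid into its chloride without releasing HCl, so the enol ether should survive, and C-acylation of the diazoalkane (first stage of the Arndt–Eistert sequence) followed by loss of the labile C-silyl group on aqueous work-up should give the diazomethyl ketone.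

**Step 8**
Reactants: 16 2-diazo-1-{2-[(E)-1-methoxy-5-methylhexa-1,4-dien-2-yl]-5-[3-methoxy-5-(triisopropylsilyloxy)phenyl]furan-3-yl}ethanone
Product: 19 6-methoxy-2-[3-methoxy-5-(triisopropylsilyloxy)phenyl]-7-(3-methylbut-2-en-1-yl)-1-benzofuran-5-ol, via furan-3-ylketene 17 (not isolated), via cyclohexadienone 18 (not isolated)
Conditions: hν (365 nm LED), dry degassed PhMe (5 mM), 25 °C, then 80 °C
Reagents that add atoms: none
Why: Excitation of the s-Z diazoketone expels N2 while the furan-3-yl group shifts to the diazo carbon (photochemical Wolff rearrangement), so the diazo carbon becomes C4–H and the former carbonyl carbon becomes the ketene carbon C5 of 17. In 17 the ketene C4=C5 bond, the furan C3a=C7a bond and the enol ether C7=C6 bond form a 1,3,5-triene whose central double bond is held cis by the furan, and ring A closes by a thermal disrotatory six-electron electrocyclization that makes the C5–C6 bond and gives dienone 18. A proton shift from C6 to the carbonyl oxygen restores the furan sextet and delivers the benzofuran-5-ol 19, so the only sp3 centre formed (C6 of 18) is lost at once and no stereocentre needs control. The closest known reaction type is the phenol synthesis from dienylketenes generated by Wolff rearrangement of unsaturated diazoketones, the closing stage of the diazoketone version of the Danheiser benzannulation. The step needs chemoselectivity for rearrangement over carbene capture by the enol ether or the prenyl alkene, which metal-free direct irradiation of the s-Z conformer favours, and periselectivity for six-electron closure over (2+2) addition, dimerisation or acylation of the phenol formed, which the enforced proximity of C5 and C6, the outward-pointing methoxy group of the (E)-enol ether and high dilution in dry toluene should secure. Regiochemistry is not at issue because OH, H, OMe and prenyl at C5, C4, C6 and C7 are all fixed in 16, and the (Z)-enol ether leads to the same phenol.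

**Step 9**
Reactants: 19 6-methoxy-2-[3-methoxy-5-(triisopropylsilyloxy)phenyl]-7-(3-methylbut-2-en-1-yl)-1-benzofuran-5-ol
Product: 20 Dinklagein A, 2-(3-hydroxy-5-methoxyphenyl)-6-methoxy-7-(3-methylbut-2-en-1-yl)-1-benzofuran-5-ol
Conditions: Bu4NF (1.2 equiv), AcOH (1.2 equiv), THF, 0 °C
Reagents that add atoms: none
Why: Fluoride desilylation cleaves the aryl silyl ether through pentacoordinate silicon, and the acetic acid buffer keeps both phenols protonated so that the electron-rich product is not exposed to air as a phenoxide.

**Compound list**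
1 | 3-methoxyphenol | COc1cccc(O)c1 | starting material
2 | triisopropyl(3-methoxyphenoxy)silane | COc1cccc(O[Si](C(C)C)(C(C)C)C(C)C)c1 | intermediate
3 | 2-[3-methoxy-5-(triisopropylsilyloxy)phenyl]-4,4,5,5-tetramethyl-1,3,2-dioxaborolane | COc1cc(O[Si](C(C)C)(C(C)C)C(C)C)cc(B2OC(C)(C)C(C)(C)O2)c1 | intermediate
4 | 5-bromofuran-3-carboxylic acid | OC(=O)c1coc(Br)c1 | starting material
5 | 5-[3-methoxy-5-(triisopropylsilyloxy)phenyl]furan-3-carboxylic acid | COc1cc(O[Si](C(C)C)(C(C)C)C(C)C)cc(-c2cc(C(=O)O)co2)c1 | intermediate
6 | 4-methylpent-3-enoic acid | CC(C)=CCC(=O)O | starting material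
7 | N-methoxy-N,4-dimethylpent-3-enamide | CC(C)=CCC(=O)N(C)OC | intermediate
8 | lithium 2-lithio-5-[3-methoxy-5-(triisopropylsilyloxy)phenyl]furan-3-carboxylate | [Li]OC(=O)c1cc(-c2cc(OC)cc(O[Si](C(C)C)(C(C)C)C(C)C)c2)oc1[Li] | intermediate
9 | dilithium salt of 2-{1-hydroxy-1-[methoxy(methyl)amino]-4-methylpent-3-en-1-yl}-5-[3-methoxy-5-(triisopropylsilyloxy)phenyl]furan-3-carboxylic acid (racemic) | [Li]OC(=O)c1cc(-c2cc(OC)cc(O[Si](C(C)C)(C(C)C)C(C)C)c2)oc1C(O[Li])(CC=C(C)C)N(C)OC | intermediate
10 | 5-[3-methoxy-5-(triisopropylsilyloxy)phenyl]-2-(4-methylpent-3-enoyl)furan-3-carboxylic acid | COc1cc(O[Si](C(C)C)(C(C)C)C(C)C)cc(-c2cc(C(=O)O)c(C(=O)CC=C(C)C)o2)c1 | intermediate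
11 | (methoxymethyl)triphenylphosphonium chloride | [Cl-].COC[P+](c1ccccc1)(c1ccccc1)c1ccccc1 | starting material
12 | (methoxymethylidene)triphenylphosphorane | COC=P(c1ccccc1)(c1ccccc1)c1ccccc1 | intermediate
13 | 2-[(E)-1-methoxy-5-methylhexa-1,4-dien-2-yl]-5-[3-methoxy-5-(triisopropylsilyloxy)phenyl]furan-3-carboxylic acid | CO/C=C(\CC=C(C)C)c1oc(-c2cc(OC)cc(O[Si](C(C)C)(C(C)C)C(C)C)c2)cc1C(=O)O | intermediate
14 | 2-[(E)-1-methoxy-5-methylhexa-1,4-dien-2-yl]-5-[3-methoxy-5-(triisopropylsilyloxy)phenyl]furan-3-carbonyl chloride | CO/C=C(\CC=C(C)C)c1oc(-c2cc(OC)cc(O[Si](C(C)C)(C(C)C)C(C)C)c2)cc1C(=O)Cl | intermediate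
15 | 2-diazo-1-{2-[(E)-1-methoxy-5-methylhexa-1,4-dien-2-yl]-5-[3-methoxy-5-(triisopropylsilyloxy)phenyl]furan-3-yl}-2-(trimethylsilyl)ethanone | CO/C=C(\CC=C(C)C)c1oc(-c2cc(OC)cc(O[Si](C(C)C)(C(C)C)C(C)C)c2)cc1C(=O)C(=[N+]=[N-])[Si](C)(C)C | intermediate
16 | 2-diazo-1-{2-[(E)-1-methoxy-5-methylhexa-1,4-dien-2-yl]-5-[3-methoxy-5-(triisopropylsilyloxy)phenyl]furan-3-yl}ethanone | CO/C=C(\CC=C(C)C)c1oc(-c2cc(OC)cc(O[Si](C(C)C)(C(C)C)C(C)C)c2)cc1C(=O)C=[N+]=[N-] | intermediate
17 | 2-{2-[(E)-1-methoxy-5-methylhexa-1,4-dien-2-yl]-5-[3-methoxy-5-(triisopropylsilyloxy)phenyl]furan-3-yl}ethenone | CO/C=C(\CC=C(C)C)c1oc(-c2cc(OC)cc(O[Si](C(C)C)(C(C)C)C(C)C)c2)cc1C=C=O | intermediate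
18 | 6-methoxy-2-[3-methoxy-5-(triisopropylsilyloxy)phenyl]-7-(3-methylbut-2-en-1-yl)-1-benzofuran-5(6H)-one (racemic at C6, transient) | COC1C(=O)C=C2C=C(-c3cc(OC)cc(O[Si](C(C)C)(C(C)C)C(C)C)c3)OC2=C1CC=C(C)C | intermediate
19 | 6-methoxy-2-[3-methoxy-5-(triisopropylsilyloxy)phenyl]-7-(3-methylbut-2-en-1-yl)-1-benzofuran-5-ol | COc1cc(O[Si](C(C)C)(C(C)C)C(C)C)cc(-c2cc3cc(O)c(OC)c(CC=C(C)C)c3o2)c1 | intermediate
20 | Dinklagein A | COc1cc(O)cc(-c2cc3cc(O)c(OC)c(CC=C(C)C)c3o2)c1 | target

**Total step count:** 9
**Longest linear sequence:** 8 (steps 1, 2, 3, 5, 6, 7, 8, 9)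

**Steps most likely to fail**

**Step 8 (key step).**
- What may go wrong:
  - The neighbouring enol ether or the prenyl alkene may capture the excited diazoketone or a free carbene before the furyl group migrates.
  - Light may drive rearrangement of the 1,4-diene arm.
  - Unreacted ketene may acylate the newly formed phenol.
  - Ring closure may be slow, because the closing terminus C6 is not the nucleophilic carbon of the enol ether and furan aromaticity is interrupted on the way.
- Fallback (no light, phenol trapped as it forms): setting out from 16, the Wolff rearrangement is run in the dark with PhCO2Ag (cat.) and Et3N in THF/H2O, so that ketene 17 is hydrated to the furan-3-ylacetic acid F1 (Arndt–Eistert homologation). Any ketene that closes instead gives 19 directly. Heating with Ac2O and NaOAc in toluene dehydrates the acid to ketene 17 again under reversible thermal conditions. This is the classical closure of hexa-3,5-dienoic acids to aryl acetates, and it traps the ring-closed phenol as the C5 acetate F2. Brief methanolysis (K2CO3, MeOH, 0 °C) removes the acetate, and the route is rejoined at 19.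

**Step 6.**
- What may go wrong: the basic ylide may deprotonate the CH2 between carbonyl and alkene, so that conversion stalls and the alkene drifts into conjugation. The free acid may also slowly add to its own enol ether during isolation.
- Fallback (no ketone at all, so step 5 is bypassed as well): setting out from 5, dilithio species 8 is made as in step 5 and quenched with I2 to give the 2-iodofuran-3-carboxylic acid F3.
  - In parallel, chloroacetaldehyde dimethyl acetal is treated with LiNEt2 (3 equiv, THF) to give lithium methoxyacetylide F4.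
  - This is alkylated with prenyl bromide (DMPU) to the ynol ether 1-methoxy-5-methylhex-4-en-1-yne F5.
  - Syn-hydroboration with pinacolborane (Cp2ZrHCl cat.) should place boron on the carbon remote from oxygen and give the (Z)-alkenylboronate F6, in which hydrogen and boron are cis.
  - Suzuki–Miyaura coupling of the iodide with this boronate (Pd(dppf)Cl2, K3PO4, THF/H2O, 50 °C, pH 5 work-up) goes with retention and comes back to the route at 13, now as the single (E)-isomer.

**Step 5.**
- What may go wrong: a proton may pass from the allylic α-CH2 of 7 to the furyllithium, which returns 5. The second lithiation may also be incomplete.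
- Fallback (addition to an aldehyde, then oxidation): commercial 4-methylpent-3-en-1-ol is oxidised with Dess–Martin periodinane/NaHCO3 to 4-methylpent-3-enal F7, which is used crude. Setting out from 5, dilithio species 8 is added to this aldehyde at −78 °C, where carbonyl addition should outrun enolisation, to give the racemic hydroxy acid F8 after a pH 4–5 work-up. Oxidation of this furfuryl-type alcohol with MnO2 in CH2Cl2 comes back to the route at 10.

**Further compounds**
F1 | step 8 | 2-{2-[(E)-1-methoxy-5-methylhexa-1,4-dien-2-yl]-5-[3-methoxy-5-(triisopropylsilyloxy)phenyl]furan-3-yl}acetic acid | CO/C=C(\CC=C(C)C)c1oc(-c2cc(OC)cc(O[Si](C(C)C)(C(C)C)C(C)C)c2)cc1CC(=O)O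
F2 | step 8 | 6-methoxy-2-[3-methoxy-5-(triisopropylsilyloxy)phenyl]-7-(3-methylbut-2-en-1-yl)-1-benzofuran-5-yl acetate | COc1cc(O[Si](C(C)C)(C(C)C)C(C)C)cc(-c2cc3cc(OC(C)=O)c(OC)c(CC=C(C)C)c3o2)c1
F3 | step 6 | 2-iodo-5-[3-methoxy-5-(triisopropylsilyloxy)phenyl]furan-3-carboxylic acid | COc1cc(O[Si](C(C)C)(C(C)C)C(C)C)cc(-c2cc(C(=O)O)c(I)o2)c1
F4 | step 6 | lithium methoxyacetylide | COC#C[Li]
F5 | step 6 | 1-methoxy-5-methylhex-4-en-1-yne | COC#CCC=C(C)C
F6 | step 6 | 2-[(Z)-1-methoxy-5-methylhexa-1,4-dien-2-yl]-4,4,5,5-tetramethyl-1,3,2-dioxaborolane | CO/C=C(\CC=C(C)C)B1OC(C)(C)C(C)(C)O1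
F7 | step 5 | 4-methylpent-3-enal | CC(C)=CCC=O
F8 | step 5 | 2-(1-hydroxy-4-methylpent-3-en-1-yl)-5-[3-methoxy-5-(triisopropylsilyloxy)phenyl]furan-3-carboxylic acid (racemic) | COc1cc(O[Si](C(C)C)(C(C)C)C(C)C)cc(-c2cc(C(=O)O)c(C(O)CC=C(C)C)o2)c1
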